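## The problem

The target is a nineteen-carbon chain, numbered here C1–C19 from the pentyl end. One ether oxygen bridges C6 and C9 to give an oxolane, C7 carries a free hydroxyl, the exocyclic C10 carries the dodecanoate, and C18=C19 is a terminal alkene. Four stereocentres must be set (6S, 7S, 9R, 10R): on the ring the pentyl group and the C7 hydroxyl are cis, the C9 side chain is trans to both, and C9/C10 are threo. C6 and C7 form a vicinal syn pair that one reagent-controlled C–C bond formation can set together, and C10 is best brought in already resolved. C9 lies between the two sets and can be steered by both: by C7 through the conformation of a C9 oxocarbenium ion and by C10 through 1,2-induction. The two secondary oxygens must be distinguished from the start, because only O10 is acylated. Once the ester is present, hydride donors, organometallics and strong acid or base are excluded; the terminal alkene forbids late hydrogenation or hydroboration and competes in any metathesis. The enabling feature is that C9 is bonded both to the ring oxygen and to the oxygenated C10. The O–C9 bond can therefore begin as the acyl–oxygen bond of an ester between a C1–C8 alcohol and a C9–C19 α-oxy acid; after C9=O becomes C9=CH2, only C8–C9 is missing, and a vinyl group on C7 supplies it by five-membered ring closure. The cost is that the ring first appears as a 2,3-dihydrofuran whose C7 oxygen is allylic, so acid can expel it and aromatise the ring.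

## Retrosynthesis

**End game (22 ⇒ 21 ⇒ 19 + 20 ⇒ 18).** The C7 methoxymethyl acetal, the C10 acyl–oxygen bond and the C10 O–Si bond are cut in that order. Acylation of 19 with 20 is placed late so that the ester in 21 meets only one further reagent. O7 is an acetal because the fragment synthesis delivers it so, and O10 is a silyl ether because fluoride frees it from 18 without touching the acetal. The forward sequence needs an acetal cleavage that spares the ester, the alkene and the ring ether.

**C9–H (18 ⇒ 17 ⇒ 16).** The C9–H bond is cut back to a C9 oxocarbenium ion, stored as methyl ketal 17, which comes from methanol addition to the cyclic enol ether 16. Hydrogenation or hydroboration of C8=C9 is rejected: it would also attack C18=C19 and would add from the face away from the C7 oxygen, which gives the wrong C9 epimer. The forward step needs hydride delivery to the face of C9 syn to O7.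

**C8=C9 (16 ⇒ 15), the key cut.** The ring is opened at the double bond to the diene enol ether 15. The neighbouring cuts, closing O–C9 or O–C6 by substitution, would need one of two similar secondary alcohols activated selectively and the reacting carbon prepared with inverted configuration. Metathesis needs neither, forms no stereocentre, and leaves an acyclic precursor. It is asked to prefer five-ring closure over reaction at C18=C19.

**C9=CH2 (15 ⇒ 14).** The methylene carbon is removed to give ester 14. This turns the enol ether linkage into a bond that simple acylation can form, and requires a non-basic, non-acidic carbonyl methylenation.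

**Acyl–oxygen bond (14 ⇒ 6 + 13).** The ester, which is the future ring O–C9 bond, is cut into acid 6 (C9–C19, with C10) and alcohol 13 (C1–C8, with C6 and C7). The two halves are of similar size and each carries its own stereocentres, so the route is convergent.

**C6–C7 (13 ⇒ 7 + 8, through 9–12).** Alkoxyallylboration of aldehyde 7 with the reagent made from allyl ether 8 forms C6–C7. In one operation it gives the syn relationship, the absolute configuration, O6 free with O7 protected, and the C8 vinyl group. A diene dihydroxylation would give the same diol without differentiating the two hydroxyls.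

**C11–C12 (6 ⇒ 5 ⇒ 4 ⇒ 1 + 2, through 3).** Acid 6 is traced through ester 5 to hydroxy ester 4, which is cut between C11 and C12 into the organomagnesium reagent 3 from bromide 1 and the glycidic ester 2. C10 is bought rather than made. An auxiliary-controlled α-hydroxylation of a preformed C11 acyl chain would cost one more step. The forward step needs attack at the epoxide CH2 rather than the ester carbonyl.

## Roads not taken

**Alternative 1:** The ring O–C6 bond is cut and C5–C10 are traced to D-glucose A1 (sugar C1–C6 become C10–C5). In the forward key step the 3-deoxy 5-O-mesyl acetonide A2 is treated with acidic methanol. The acetonide opens to the dimethyl acetal and the freed O2 hydroxyl displaces the mesylate at sugar C5 with inversion, closing the oxolane A3.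
- Merits: C7 and C9 come unchanged from the sugar and C6 from a clean SN2 inversion, so all three ring centres are fixed without any facial selection. In this respect it is more secure than the chosen plan, which sets C9 by substrate control.
- Weak points: A2 requires deoxygenation at sugar C3, a butyl extension at sugar C6 and selective sulfonylation, so the sequence is linear and long. After A3, C10 must be created by adding a C9 alkenyl organometallic to an α-alkoxy aldehyde, where chelation favours the needed threo isomer but seldom completely. The O7/O10 differentiation problem remains.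
- Comparison: the chosen plan answers with convergence, a C10 centre fixed before coupling, and a C9 reduction in which ring control and 1,2-induction point the same way.

**Alternative 2:** The C5–C6 and O–C7 bonds are cut together. Photoexcited pentanal A4 would add across the C6=C7 enol ether of dihydrofuran A5, which already carries the C10 ester, to give the fused oxetane A6 (Paternò–Büchi reaction).
- Merits: it is the shortest construction on paper. The cis ring fusion guarantees the cis relationship of the C6 chain and the C7 oxygen, the regiochemistry expected for a 2,3-dihydrofuran is the one needed, and the configuration at the butyl-bearing carbon is irrelevant because it ends as CH2. In brevity it beats the chosen plan.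
- Weak points: the C5–O bond of the oxetane must then be cleaved reductively while the C7–O bond is kept. No selective method exists for an unactivated dialkyl oxetane, and hydride reagents would attack the dodecanoate. An aliphatic aldehyde with γ-hydrogens also fragments photochemically, and face selection rests only on the remote C9 substituent.
- Comparison: the chosen plan is longer but uses only operations with direct precedent.

**Alternative 3:** The O–C9 bond is formed by a 1,2-oxygen shift. Tl(NO3)3 (trivalent thallium) or PhI(OH)OTs in methanol attacks C9 of dihydropyran A7; the ring oxygen migrates from C10 to C9 and C10 leaves the ring as a dimethyl acetal, giving oxolane A8.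
- Merits: the contraction is stereospecific (anti addition, then migration with inversion at C9), so C9 depends only on which face the electrophile takes. The C7 silyl ether would allow a fluoride deprotection as the last step, which is gentler beside an ester than the acetal cleavage of the chosen plan.
- Weak points: thallium toxicity, or thinner precedent for the iodine variant on alkyl-substituted dihydropyrans; competing plain 1,2-addition without migration; a multistep enantioselective synthesis of A7; and, as in Alternative 1, a late addition to the C10 aldehyde of only moderate selectivity.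
- Comparison: the chosen plan offers a preset C10, two short fragment syntheses and no heavy-metal oxidant.

Key step: step 7

## Route

Remark: carbons are numbered C1–C19 from the pentyl end throughout. Ketal 17 is carried forward as the mixture of C9 anomers, since both ionise to the same cation in step 9. Ipc = (1S,2R,3S,5S)-2,6,6-trimethylbicyclo[3.1.1]hept-3-yl.

Step 1
Reactants: 1 8-bromooct-1-ene; 2 methyl (2R)-oxirane-2-carboxylate
Product: 4 methyl (2R)-2-hydroxyundec-10-enoate, via oct-7-enylmagnesium bromide 3 (not isolated)
Conditions: Mg, THF, rt; then added to 2, CuI (10 mol%), THF, −40 → −20 °C; sat. aq. NH4Cl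
Reagents that add atoms: none
Why: Copper-catalysed ring opening of a glycidic ester by a Grignard reagent; the organocopper species attacks the unsubstituted epoxide carbon in an SN2 step at low temperature faster than the ester carbonyl. The stereocentre is not touched, so the (R) configuration of 2 becomes C10 of the target.

Step 2
Reactants: 4 methyl (2R)-2-hydroxyundec-10-enoate
Product: 5 methyl (2R)-2-(tert-butyldimethylsilyloxy)undec-10-enoate
Conditions: TBSCl, imidazole, DMF, rt
Reagents that add atoms: tert-butyldimethylsilyl chloride, CC(C)(C)[Si](C)(C)Cl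
Why: Standard silylation of a secondary alcohol with imidazole as base and acyl-transfer-type activator; no bond to the stereocentre is broken.

Step 3
Reactants: 5 methyl (2R)-2-(tert-butyldimethylsilyloxy)undec-10-enoate
Product: 6 (2R)-2-(tert-butyldimethylsilyloxy)undec-10-enoic acid
Conditions: LiOH·H2O, THF/H2O 3:1, 0 °C → rt; then 1 M HCl to pH 3, 0 °C
Reagents that add atoms: lithium hydroxide, [Li+].[OH-]
Why: Saponification of a methyl ester; the carboxylate formed is not enolised under these mild conditions, so C10 should keep its configuration, and the secondary silyl ether tolerates cold aqueous LiOH and brief mild acidification.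

Step 4
Reactants: 7 hexanal; 8 3-(methoxymethoxy)prop-1-ene
Product: 13 (3S,4S)-3-(methoxymethoxy)non-1-en-4-ol, via (Z)-alkoxyallyllithium 9 (not isolated), via boron ate complex 10 (not isolated), via (Z)-alkoxyallylborane 11 (not isolated), via borinic ester 12 (not isolated)
Conditions: 8, s-BuLi, THF, −78 °C; (+)-Ipc2BOMe [from (−)-α-pinene], −78 °C; BF3·OEt2, −78 °C; 7, −78 °C; then 3 M NaOH, 30% H2O2, 0 °C → rt
Reagents that add atoms: none
Why: Brown (Z)-γ-alkoxyallylboration: the chelated lithiated ether 9 is trapped on boron, BF3 removes methoxide from 10, and the (Z)-allylborane 11 adds to the aldehyde through a chair Zimmerman–Traxler transition state. The Z geometry enforces the syn C6–OH/C7–OMOM relationship, and the isopinocampheyl groups from (−)-α-pinene direct attack to the Re face of hexanal, giving (3S,4S). Oxidative work-up cleaves the borinic ester 12 without affecting the acetal or alkene.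

Step 5
Reactants: 6 (2R)-2-(tert-butyldimethylsilyloxy)undec-10-enoic acid; 13 (3S,4S)-3-(methoxymethoxy)non-1-en-4-ol
Product: 14 (3S,4S)-3-(methoxymethoxy)non-1-en-4-yl (2R)-2-(tert-butyldimethylsilyloxy)undec-10-enoate
Conditions: DCC, DMAP (0.2 equiv), CH2Cl2, 0 °C → rt
Reagents that add atoms: none
Why: Steglich esterification through the O-acylisourea and acylpyridinium ion; the α-silyloxy acid is only weakly α-acidic, so C10 should be retained, and the C–O bond of the alcohol is not broken, so C6 is retained.

Step 6
Reactants: 14 (3S,4S)-3-(methoxymethoxy)non-1-en-4-yl (2R)-2-(tert-butyldimethylsilyloxy)undec-10-enoate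
Product: 15 (3R)-3-(tert-butyldimethylsilyloxy)-2-{[(3S,4S)-3-(methoxymethoxy)non-1-en-4-yl]oxy}dodeca-1,11-diene
Conditions: Cp2TiMe2 (3 equiv), toluene, 75 °C, dark; filtration through basic Al2O3 (hexane/Et3N)
Reagents that add atoms: dimethyltitanocene Cp2TiMe2, [CH3-].[CH3-].[Ti+4].[cH-]1cccc1.[cH-]1cccc1
Why: Petasis methylenation of an ester: thermolysis gives Cp2Ti=CH2, which undergoes (2+2) addition to the ester carbonyl and cycloreversion to the enol ether and Cp2TiO. The reagent is neither basic nor acidic, so the silyl ether, acetal, alkenes and all three stereocentres should survive.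

Step 7
Reactants: 15 (3R)-3-(tert-butyldimethylsilyloxy)-2-{[(3S,4S)-3-(methoxymethoxy)non-1-en-4-yl]oxy}dodeca-1,11-diene
Product: 16 (2S,3S)-5-[(1R)-1-(tert-butyldimethylsilyloxy)dec-9-en-1-yl]-3-(methoxymethoxy)-2-pentyl-2,3-dihydrofuran
Conditions: RuCl2(=CHPh)(H2IMes)(PCy3) (second-generation Grubbs catalyst, 2 × 5 mol%), 1,4-benzoquinone (10 mol%), toluene (0.002 M), 70 °C, Ar sparge; then ethylene (1 atm), 40 °C; filtration through Et3N-deactivated SiO2
Reagents that add atoms: none
Why: Ring-closing metathesis of an ester-derived enol ether; the closest known reaction type is the closure of olefinic enol ethers, made by titanium methylenation of esters, to five- and six-membered cyclic enol ethers. The ruthenium benzylidene exchanges onto the monosubstituted C8 vinyl group, the new alkylidene adds to the 1,1-disubstituted enol ether in a (2+2) step that joins C8 to C9, and cycloreversion of the ruthenacyclobutane releases 16 and Ru=CH2, with ethylene as the only co-product. The single ring is closed by forming the endocyclic C8=C9 bond of a five-membered ring (O, C6, C7, C8, C9). No stereocentre is formed, and C6, C7 and C10 are untouched under these neutral conditions. The selectivity needed is ring closure over cross metathesis at C18=C19: high dilution favours the intramolecular path, and a carbene on C18 can close only a ten- or fourteen-membered ring. Any C18-linked homodimer still cyclises at both ends and is cut back to the terminal alkene by the ethylene purge, because the trisubstituted cyclic enol ether does not re-enter metathesis. Benzoquinone suppresses alkene migration by ruthenium hydrides, and the amine-treated silica prevents acid-induced loss of the allylic C7 acetal.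

Step 8
Reactants: 16 (2S,3S)-5-[(1R)-1-(tert-butyldimethylsilyloxy)dec-9-en-1-yl]-3-(methoxymethoxy)-2-pentyl-2,3-dihydrofuran
Product: 17 (2S,3S)-5-[(1R)-1-(tert-butyldimethylsilyloxy)dec-9-en-1-yl]-5-methoxy-3-(methoxymethoxy)-2-pentyloxolane (both C5 anomers)
Conditions: MeOH (20 equiv), pyridinium p-toluenesulfonate (5 mol%), CH2Cl2, 0 °C; Et3N quench
Reagents that add atoms: methanol, CO
Why: Acid-catalysed addition of an alcohol to a cyclic enol ether (2-deoxyglycoside formation from a glycal): protonation at C8 gives the C9 oxocarbenium ion, which methanol in excess traps faster than the C7 acetal can ionise. The weak acid should leave the silyl ether and acetal intact, and the C9 configuration is irrelevant.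

Step 9
Reactants: 17 (2S,3S)-5-[(1R)-1-(tert-butyldimethylsilyloxy)dec-9-en-1-yl]-5-methoxy-3-(methoxymethoxy)-2-pentyloxolane
Product: 18 (2S,3S,5R)-5-[(1R)-1-(tert-butyldimethylsilyloxy)dec-9-en-1-yl]-3-(methoxymethoxy)-2-pentyloxolane
Conditions: Et3SiH (5 equiv), BF3·OEt2 (2 equiv), CH2Cl2, −78 °C; sat. aq. NaHCO3 at −78 °C
Reagents that add atoms: none
Why: Silane reduction of a cyclic ketal through its oxocarbenium ion (ionic hydrogenation, as in C-glycoside synthesis). The cation adopts the envelope with the C7 alkoxy group pseudoaxial and the C6 pentyl pseudoequatorial, and hydride adds to C9 from the inside face, syn to O7, placing the side chain trans to pentyl (9R). Polar Felkin–Anh induction from the C10 silyloxy group favours the same threo C9/C10 product.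

Step 10
Reactants: 18 (2S,3S,5R)-5-[(1R)-1-(tert-butyldimethylsilyloxy)dec-9-en-1-yl]-3-(methoxymethoxy)-2-pentyloxolane
Product: 19 (1R)-1-[(2R,4S,5S)-4-(methoxymethoxy)-5-pentyloxolan-2-yl]dec-9-en-1-ol
Conditions: Bu4NF (1.5 equiv), THF, 0 °C → rt
Reagents that add atoms: none
Why: Fluoride cleavage of a silyl ether, driven by the Si–F bond; the acetal, ring ether and alkene are inert to fluoride.

Step 11
Reactants: 19 (1R)-1-[(2R,4S,5S)-4-(methoxymethoxy)-5-pentyloxolan-2-yl]dec-9-en-1-ol; 20 dodecanoyl chloride
Product: 21 (1R)-1-[(2R,4S,5S)-4-(methoxymethoxy)-5-pentyloxolan-2-yl]dec-9-en-1-yl dodecanoate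
Conditions: 20 (1.3 equiv), pyridine, DMAP (10 mol%), CH2Cl2, 0 °C → rt
Reagents that add atoms: none
Why: DMAP-catalysed acylation of a secondary alcohol by an acid chloride; the C10–O bond is not broken, so the configuration is retained, and O7 is still masked.

Step 12
Reactants: 21 (1R)-1-[(2R,4S,5S)-4-(methoxymethoxy)-5-pentyloxolan-2-yl]dec-9-en-1-yl dodecanoate
Product: 22 (1R)-1-[(2R,4S,5S)-4-hydroxy-5-pentyloxolan-2-yl]dec-9-en-1-yl dodecanoate
Conditions: Me2BBr (3 equiv), CH2Cl2, −78 °C; then THF/sat. aq. NaHCO3, −78 °C → rt
Reagents that add atoms: none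
Why: Cleavage of a methoxymethyl ether by bromodimethylborane: boron binds the acetal oxygen and bromide opens the acetal at −78 °C, where esters, alkenes and cyclic ethers do not react. Hydrolysis on work-up frees the C7 hydroxyl without breaking the C7–O bond.

## Compound list

1 | 8-bromooct-1-ene | C=CCCCCCCBr | starting material
2 | methyl (2R)-oxirane-2-carboxylate (methyl (R)-glycidate) | COC(=O)[C@H]1CO1 | starting material
3 | oct-7-en-1-ylmagnesium bromide | C=CCCCCCC[Mg]Br | intermediate
4 | methyl (2R)-2-hydroxyundec-10-enoate | C=CCCCCCCC[C@@H](O)C(=O)OC | intermediate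
5 | methyl (2R)-2-(tert-butyldimethylsilyloxy)undec-10-enoate | C=CCCCCCCC[C@@H](O[Si](C)(C)C(C)(C)C)C(=O)OC | intermediate
6 | (2R)-2-(tert-butyldimethylsilyloxy)undec-10-enoic acid | C=CCCCCCCC[C@@H](O[Si](C)(C)C(C)(C)C)C(=O)O | intermediate
7 | hexanal | CCCCCC=O | starting material
8 | 3-(methoxymethoxy)prop-1-ene | C=CCOCOC | starting material
9 | [(2Z)-3-(methoxymethoxy)prop-2-en-1-yl]lithium | [Li]C/C=C\OCOC | intermediate
10 | lithium methoxy[(2Z)-3-(methoxymethoxy)prop-2-en-1-yl]bis(Ipc)borate | [Li+].CO[B-](C/C=C\OCOC)([C@H]1C[C@H]2C[C@@H]([C@@H]1C)C2(C)C)[C@H]1C[C@H]2C[C@@H]([C@@H]1C)C2(C)C | intermediate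
11 | [(2Z)-3-(methoxymethoxy)prop-2-en-1-yl]bis(Ipc)borane | COCO/C=C\CB([C@H]1C[C@H]2C[C@@H]([C@@H]1C)C2(C)C)[C@H]1C[C@H]2C[C@@H]([C@@H]1C)C2(C)C | intermediate
12 | (3S,4S)-3-(methoxymethoxy)non-1-en-4-yl bis(Ipc)borinate | C=C[C@H](OCOC)[C@@H](OB([C@H]1C[C@H]2C[C@@H]([C@@H]1C)C2(C)C)[C@H]1C[C@H]2C[C@@H]([C@@H]1C)C2(C)C)CCCCC | intermediate
13 | (3S,4S)-3-(methoxymethoxy)non-1-en-4-ol | C=C[C@H](OCOC)[C@@H](O)CCCCC | intermediate
14 | (3S,4S)-3-(methoxymethoxy)non-1-en-4-yl (2R)-2-(tert-butyldimethylsilyloxy)undec-10-enoate | C=CCCCCCCC[C@@H](O[Si](C)(C)C(C)(C)C)C(=O)O[C@@H](CCCCC)[C@@H](OCOC)C=C | intermediate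
15 | (3R)-3-(tert-butyldimethylsilyloxy)-2-{[(3S,4S)-3-(methoxymethoxy)non-1-en-4-yl]oxy}dodeca-1,11-diene | C=CCCCCCCC[C@@H](O[Si](C)(C)C(C)(C)C)C(=C)O[C@@H](CCCCC)[C@@H](OCOC)C=C | intermediate
16 | (2S,3S)-5-[(1R)-1-(tert-butyldimethylsilyloxy)dec-9-en-1-yl]-3-(methoxymethoxy)-2-pentyl-2,3-dihydrofuran | C=CCCCCCCC[C@@H](O[Si](C)(C)C(C)(C)C)C1=C[C@H](OCOC)[C@H](CCCCC)O1 | intermediate
17 | (2S,3S)-5-[(1R)-1-(tert-butyldimethylsilyloxy)dec-9-en-1-yl]-5-methoxy-3-(methoxymethoxy)-2-pentyloxolane, both C5 anomers | C=CCCCCCCC[C@@H](O[Si](C)(C)C(C)(C)C)C1(OC)C[C@H](OCOC)[C@H](CCCCC)O1 | intermediate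
18 | (2S,3S,5R)-5-[(1R)-1-(tert-butyldimethylsilyloxy)dec-9-en-1-yl]-3-(methoxymethoxy)-2-pentyloxolane | C=CCCCCCCC[C@@H](O[Si](C)(C)C(C)(C)C)[C@H]1C[C@H](OCOC)[C@H](CCCCC)O1 | intermediate
19 | (1R)-1-[(2R,4S,5S)-4-(methoxymethoxy)-5-pentyloxolan-2-yl]dec-9-en-1-ol | C=CCCCCCCC[C@@H](O)[C@H]1C[C@H](OCOC)[C@H](CCCCC)O1 | intermediate
20 | dodecanoyl chloride | CCCCCCCCCCCC(Cl)=O | starting material
21 | (1R)-1-[(2R,4S,5S)-4-(methoxymethoxy)-5-pentyloxolan-2-yl]dec-9-en-1-yl dodecanoate | C=CCCCCCCC[C@@H](OC(=O)CCCCCCCCCCC)[C@H]1C[C@H](OCOC)[C@H](CCCCC)O1 | intermediate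
22 | (1R)-1-[(2R,4S,5S)-4-hydroxy-5-pentyloxolan-2-yl]dec-9-en-1-yl dodecanoate | C=CCCCCCCC[C@@H](OC(=O)CCCCCCCCCCC)[C@H]1C[C@H](O)[C@H](CCCCC)O1 | target

## Step count and least certain steps

Total: 12 steps. Longest linear sequence: 11 steps (steps 1–3 and 5–12, from bromide 1); the alcohol branch (step 4) joins at step 5.

**Step 7 (key step).** The most likely failure is cross metathesis and oligomerisation through the unhindered C18=C19 alkene outrunning ring closure. The catalyst loads faster there than on the branched allylic C8 vinyl group, and closure onto the electron-rich 1,1-disubstituted enol ether is slow. Alkene migration by ruthenium hydrides and acid-induced loss of the allylic acetal during isolation are secondary risks. The fallback removes the remote alkene from play before metathesis. From acid 6, pyridinium tribromide (CH2Cl2, 0 °C) should give (2R)-10,11-dibromo-2-(tert-butyldimethylsilyloxy)undecanoic acid F1. Esterification with 13 as in step 5 gives the dibromo ester F2, and Cp2TiMe2 as in step 6 gives the dibromo enol ether F3. RuCl2(=CHPh)(H2IMes)(PCy3) then meets only the C8 vinyl group and the enol ether, and should close the dibromo dihydrofuran F4 at ordinary concentration. Zn dust (DMF, Et3N, rt) removes both bromine atoms and regenerates the terminal alkene, returning to 16.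

**Step 9.** Facial selectivity at C9 may erode if the C7 acetal oxygen bridges to the cation or the other envelope competes. The Lewis acid may also cleave the methoxymethyl group or drive elimination toward the furan. The fallback sets C9 by anchimeric control and avoids the acid-catalysed ketalisation. From 16, N-iodosuccinimide and methanol (CH2Cl2, NaHCO3, −78 °C) should add iodine to C8 on the face away from the C7 oxygen and methoxide to C9 trans to it, giving the 8-iodo methyl ketal F5. Et3SiH with Me3SiOTf (−78 °C) reduces F5 through an iodine-bridged cation that hydride can open only anti to iodine, that is from the face of O7, giving the 8-iodo oxolane F6. Bu3SnH with azobisisobutyronitrile (toluene, 80 °C) removes the iodine and returns to 18.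

**Step 1.** Addition of the organomagnesium reagent to the ester carbonyl of 2, or base-induced oligomerisation of the glycidate, may compete with epoxide opening. The fallback opens an epoxide with no carbonyl group and adjusts the oxidation state afterwards. Reagent 3 (from 1) with CuI and (R)-2-[(trityloxy)methyl]oxirane gives (2R)-1-(trityloxy)undec-10-en-2-ol F7. TBSCl/imidazole gives the silyl ether F8. Camphorsulfonic acid in MeOH/CH2Cl2 at 0 °C removes the trityl group to give (2R)-2-(tert-butyldimethylsilyloxy)undec-10-en-1-ol F9. TEMPO with PhI(OAc)2 (MeCN/H2O) oxidises the primary alcohol to the acid, returning to 6.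

**Step 12.** Acetal cleavage may be accompanied by migration or loss of the C10 dodecanoate, or by opening of the oxolane by the boron halide if the temperature rises. The fallback moves the acetal cleavage ahead of the ester and ends with a neutral oxidative deprotection. From 18, Me2BBr (−78 °C) gives (2S,3S,5R)-5-[(1R)-1-(tert-butyldimethylsilyloxy)dec-9-en-1-yl]-2-pentyloxolan-3-ol F10. NaH, 4-methoxybenzyl chloride and Bu4NI (DMF, 0 °C) give the 4-methoxybenzyl ether F11. Bu4NF frees the C10 alcohol F12, and acylation with 20 as in step 11 gives the ester F13. 2,3-Dichloro-5,6-dicyano-1,4-benzoquinone (CH2Cl2/pH 7 buffer, 0 °C) removes the benzyl ether and returns to 22.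

## Further compounds

F1 | step 7 | (2R)-10,11-dibromo-2-(tert-butyldimethylsilyloxy)undecanoic acid (both C10 epimers) | BrCC(Br)CCCCCCC[C@@H](O[Si](C)(C)C(C)(C)C)C(=O)O
F2 | step 7 | (3S,4S)-3-(methoxymethoxy)non-1-en-4-yl (2R)-10,11-dibromo-2-(tert-butyldimethylsilyloxy)undecanoate | BrCC(Br)CCCCCCC[C@@H](O[Si](C)(C)C(C)(C)C)C(=O)O[C@@H](CCCCC)[C@@H](OCOC)C=C
F3 | step 7 | (3R)-11,12-dibromo-3-(tert-butyldimethylsilyloxy)-2-{[(3S,4S)-3-(methoxymethoxy)non-1-en-4-yl]oxy}dodec-1-ene | BrCC(Br)CCCCCCC[C@@H](O[Si](C)(C)C(C)(C)C)C(=C)O[C@@H](CCCCC)[C@@H](OCOC)C=C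
F4 | step 7 | (2S,3S)-5-[(1R)-9,10-dibromo-1-(tert-butyldimethylsilyloxy)decyl]-3-(methoxymethoxy)-2-pentyl-2,3-dihydrofuran | BrCC(Br)CCCCCCC[C@@H](O[Si](C)(C)C(C)(C)C)C1=C[C@H](OCOC)[C@H](CCCCC)O1
F5 | step 9 | 8-iodo methyl ketal: 17 with iodine at C8 on the ring face opposite the C7 oxygen and the C9 methoxy group trans to iodine; C6, C7, C10 as in 17 | C=CCCCCCCC[C@@H](O[Si](C)(C)C(C)(C)C)[C@@]1(OC)[C@@H](I)[C@H](OCOC)[C@H](CCCCC)O1
F6 | step 9 | 8-iodo oxolane: 18 with iodine at C8 trans to the C7 oxygen and cis to the C9 side chain; C6, C7, C9, C10 as in 18 | C=CCCCCCCC[C@@H](O[Si](C)(C)C(C)(C)C)[C@H]1[C@@H](I)[C@H](OCOC)[C@H](CCCCC)O1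
F7 | step 1 | (2R)-1-(trityloxy)undec-10-en-2-ol | C=CCCCCCCC[C@@H](O)COC(c1ccccc1)(c1ccccc1)c1ccccc1
F8 | step 1 | tert-butyldimethyl{[(2R)-1-(trityloxy)undec-10-en-2-yl]oxy}silane | C=CCCCCCCC[C@@H](O[Si](C)(C)C(C)(C)C)COC(c1ccccc1)(c1ccccc1)c1ccccc1
F9 | step 1 | (2R)-2-(tert-butyldimethylsilyloxy)undec-10-en-1-ol | C=CCCCCCCC[C@@H](O[Si](C)(C)C(C)(C)C)CO
F10 | step 12 | (2S,3S,5R)-5-[(1R)-1-(tert-butyldimethylsilyloxy)dec-9-en-1-yl]-2-pentyloxolan-3-ol | C=CCCCCCCC[C@@H](O[Si](C)(C)C(C)(C)C)[C@H]1C[C@H](O)[C@H](CCCCC)O1
F11 | step 12 | (2S,3S,5R)-5-[(1R)-1-(tert-butyldimethylsilyloxy)dec-9-en-1-yl]-3-[(4-methoxybenzyl)oxy]-2-pentyloxolane | C=CCCCCCCC[C@@H](O[Si](C)(C)C(C)(C)C)[C@H]1C[C@H](OCc2ccc(OC)cc2)[C@H](CCCCC)O1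
F12 | step 12 | (1R)-1-[(2R,4S,5S)-4-[(4-methoxybenzyl)oxy]-5-pentyloxolan-2-yl]dec-9-en-1-ol | C=CCCCCCCC[C@@H](O)[C@H]1C[C@H](OCc2ccc(OC)cc2)[C@H](CCCCC)O1
F13 | step 12 | (1R)-1-[(2R,4S,5S)-4-[(4-methoxybenzyl)oxy]-5-pentyloxolan-2-yl]dec-9-en-1-yl dodecanoate | C=CCCCCCCC[C@@H](OC(=O)CCCCCCCCCCC)[C@H]1C[C@H](OCc2ccc(OC)cc2)[C@H](CCCCC)O1
A1 | alternative 1 | D-glucose (open-chain form) | O=C[C@H](O)[C@@H](O)[C@H](O)[C@H](O)CO
A2 | alternative 1 | (1R)-1-[(3aR,5S,6aR)-2,2-dimethyltetrahydrofuro[2,3-d][1,3]dioxol-5-yl]hexyl methanesulfonate | CCCCC[C@@H](OS(C)(=O)=O)[C@@H]1C[C@H]2OC(C)(C)O[C@H]2O1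
A3 | alternative 1 | (2S,3S,5R)-5-(dimethoxymethyl)-2-pentyloxolan-3-ol | COC(OC)[C@H]1C[C@H](O)[C@H](CCCCC)O1
A4 | alternative 2 | pentanal | CCCCC=O
A5 | alternative 2 | (1R)-1-[(2R)-2,3-dihydrofuran-2-yl]dec-9-en-1-yl dodecanoate | C=CCCCCCCC[C@@H](OC(=O)CCCCCCCCCCC)[C@H]1CC=CO1
A6 | alternative 2 | (1R)-1-(7-butyl-2,6-dioxabicyclo[3.2.0]heptan-3-yl)dec-9-en-1-yl dodecanoate (exo-butyl epimer) | C=CCCCCCCC[C@@H](OC(=O)CCCCCCCCCCC)[C@H]1C[C@@H]2O[C@@H](CCCC)[C@@H]2O1
A7 | alternative 3 | tert-butyldimethyl{[(2S,3S)-2-pentyl-3,4-dihydro-2H-pyran-3-yl]oxy}silane | CCCCC[C@@H]1OC=CC[C@@H]1O[Si](C)(C)C(C)(C)C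
A8 | alternative 3 | (2S,3S,5R)-3-(tert-butyldimethylsilyloxy)-5-(dimethoxymethyl)-2-pentyloxolane | COC(OC)[C@H]1C[C@H](O[Si](C)(C)C(C)(C)C)[C@H](CCCCC)O1
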